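## Retrosynthetic overview

1. Plakortolide L (21) comes from diimide saturation of the C12=C13 olefin in 20. Compound 20 comes from axial C6 methylation of the cyclic peroxycarbenium ion derived from the 6‑methoxy peroxyketal 18.
2. 18 comes from butenolide 11 and phosphonium salt 13 in one flask: ozonolysis of the cycloheptene in MeOH, 6‑exo oxa‑Michael closure of the 1,2‑dioxane, then Wittig formation of C12=C13.
3. Enabling feature: the peroxide‑bearing dioxane carbon C6 and chain carbon C12 are bridged by five CH2 groups (C7–C11). C6–C12 can therefore be stored as a cycloheptene whose C6=C12 bond, on Criegee cleavage, leaves O–O on C6 and CHO on C12. C3 is the β‑carbon of the C1–C4 butenolide ring and accepts that hydroperoxide.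
4. 11 comes from (R)‑2‑methylglycidol (source of C4), a cycloheptenyl Grignard reagent made from cycloheptanone (C6–C12), and a Still–Gennari phosphonate (C1–C2).
5. Ring order: γ‑lactone (step 6), then 1,2‑dioxane (step 8). The carbocycle is consumed in step 8.

Key step: step 8

Remark: plakortolide numbering is used throughout (C1 lactone C=O, C2 CH2, C3 CH–OO, C4 C(CH3)–O–C1, C5 ring CH2, C6 C(CH3)–OO, C7–C18 chain, phenyl on C18), and 1, 3, 9 and 12 are taken to be commercial.

## Route

Step 1
Reactants: 1 cycloheptanone
Product: 2 1-bromocyclohept-1-ene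
Conditions: (PhO)3P, Br2, Et3N, CH2Cl2, −60 °C → reflux
Reagents that add atoms: bromine BrBr
Why: The bromophosphorane formed in situ activates the carbonyl oxygen, bromide adds, and Et3N‑induced loss of HBr leaves the vinyl bromide (phosphite–halogen conversion of an enolisable ketone into a vinyl halide); no stereocentre is involved.

Step 2
Reactants: 3 (R)-2-methylglycidol
Product: 4 tert-butyl(dimethyl){[(2S)-2-methyloxiran-2-yl]methoxy}silane
Conditions: TBSCl, imidazole, CH2Cl2, 0 °C → rt
Reagents that add atoms: tert-butyldimethylsilyl chloride CC(C)(C)[Si](C)(C)Cl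
Why: Standard silylation of a primary alcohol; the C4 geometry comes unchanged from 3 (the R→S change is only a CIP priority change).

Step 3
Reactants: 2 1-bromocyclohept-1-ene; 4 tert-butyl(dimethyl){[(2S)-2-methyloxiran-2-yl]methoxy}silane
Product: 6 (2S)-1-[(tert-butyldimethylsilyl)oxy]-3-(cyclohept-1-en-1-yl)-2-methylpropan-2-ol, via cycloheptenylmagnesium bromide 5 (not isolated)
Conditions: Mg, THF, reflux; then CuI (10 mol %), 4, THF, −30 → 0 °C; aqueous work-up
Reagents that add atoms: none
Why: Copper‑catalysed SN2 opening of a 2,2‑disubstituted epoxide by an alkenyl Grignard reagent occurs at the unsubstituted CH2 (future C5), so the C5–C6 bond forms without touching any bond to C4 and its configuration is retained.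

Step 4
Reactants: 6 (2S)-1-[(tert-butyldimethylsilyl)oxy]-3-(cyclohept-1-en-1-yl)-2-methylpropan-2-ol
Product: 7 (2S)-3-(cyclohept-1-en-1-yl)-2-methylpropane-1,2-diol
Conditions: TBAF, THF, 0 °C → rt
Reagents that add atoms: none
Why: Fluoride cleaves the primary Si–O bond, driven by the strong Si–F bond (standard TBS removal), and leaves the tertiary alcohol, the ring alkene and C4 untouched.

Step 5
Reactants: 7 (2S)-3-(cyclohept-1-en-1-yl)-2-methylpropane-1,2-diol
Product: 8 (2S)-3-(cyclohept-1-en-1-yl)-2-hydroxy-2-methylpropanal
Conditions: IBX, DMSO, rt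
Reagents that add atoms: none
Why: IBX oxidises the primary carbinol of a 1,2‑diol to the α‑hydroxy aldehyde without glycol cleavage, the tertiary OH and the alkene are inert, and the fully substituted C4 cannot epimerise.

Step 6
Reactants: 8 (2S)-3-(cyclohept-1-en-1-yl)-2-hydroxy-2-methylpropanal; 9 methyl bis(2,2,2-trifluoroethyl)phosphonoacetate
Product: 11 (5S)-5-(cyclohept-1-en-1-ylmethyl)-5-methylfuran-2(5H)-one, via Z-hydroxy enoate 10 (not isolated)
Conditions: 9, KHMDS, 18-crown-6, THF, −78 °C, then 8; warm to rt
Reagents that add atoms: none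
Why: The Still–Gennari variant of the Horner–Wadsworth–Emmons reaction gives the Z‑enoate under kinetic control, and its cis‑placed tertiary hydroxyl lactonises spontaneously (Thorpe–Ingold assistance) to the butenolide, closing the γ‑lactone ring with C4 untouched.

Step 7
Reactants: 12 (6-bromohexyl)benzene
Product: 13 triphenyl(6-phenylhexyl)phosphonium bromide
Conditions: PPh3, MeCN, reflux
Reagents that add atoms: triphenylphosphine c1ccc(cc1)P(c1ccccc1)c1ccccc1
Why: SN2 quaternisation of triphenylphosphine by an unhindered primary bromide (standard phosphonium salt formation).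

Step 8
Reactants: 11 (5S)-5-(cyclohept-1-en-1-ylmethyl)-5-methylfuran-2(5H)-one; 13 triphenyl(6-phenylhexyl)phosphonium bromide
Product: 18 (4aS,7aS)-3-methoxy-4a-methyl-3-[(6Z)-12-phenyldodec-6-en-1-yl]tetrahydro-3H-furo[3,2-c][1,2]dioxin-6(4H)-one (C6 epimers), via carbonyl oxide aldehyde 14 (not isolated), via methoxy hydroperoxide aldehyde 15 (not isolated), via peroxyketal lactone aldehyde 16 (not isolated), via phosphorus ylide 17 (not isolated)
Conditions: O3, CH2Cl2–MeOH (4:1), Sudan III, −78 °C, N2 purge, evaporate (≤20 °C); K2CO3, 18-crown-6 (cat.), CH2Cl2, 0 °C; then 13, 40 °C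
Reagents that add atoms: ozone [O-][O+]=O; methanol CO
Why: Ozone adds to the electron‑rich trisubstituted C6=C12 alkene of the cycloheptene (the electron‑poor butenolide C2=C3 is spared), Criegee fragmentation places the carbonyl oxide on the more substituted C6 and the aldehyde on C12 (14), and methanol capture gives the α‑methoxy hydroperoxide 15, so ozone supplies the O–O unit of the target and ring carbons C7–C12 become the first half of the side chain. Carbonate then deprotonates the hydroperoxide, which closes the 1,2‑dioxane by 6‑exo‑trig oxa‑Michael addition to C3 of the butenolide (16); the C4–C5–C6 tether can reach only the face of C3 that is syn to C5, so C4 dictates the cis ring fusion and hence (3S), while the C6 ketal centre forms without control and is erased in step 9. The same base converts 13, added once the hydroperoxide is consumed, into ylide 17, and Wittig olefination of the C12 aldehyde forms the C12=C13 bond that unites the two halves; the olefin geometry (Z expected) is irrelevant because step 10 saturates it. The closest known reaction types are ozonolysis of cycloalkenes in methanol to terminally differentiated aldehyde/methoxy hydroperoxides, base‑catalysed cyclisation of α‑alkoxy and tertiary hydroperoxides onto enoates and butenolides to give 1,2‑dioxanes, and solid–liquid carbonate/crown‑ether Wittig reactions of non‑stabilised phosphonium salts. The step needs chemoselective ozone uptake (secured by alkene electron density and the indicator dye), regioselective Criegee fragmentation (secured by the extra alkyl substituent on C6), and the absence of free hydroperoxide and of P(III) while the ylide is present (secured by the order of addition and by using a phosphonium salt, not a phosphine).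

Step 9
Reactants: 18 (4aS,7aS)-3-methoxy-4a-methyl-3-[(6Z)-12-phenyldodec-6-en-1-yl]tetrahydro-3H-furo[3,2-c][1,2]dioxin-6(4H)-one (C6 epimers)
Product: 20 (12Z)-12,13-didehydroplakortolide L, via peroxycarbenium ion 19 (not isolated)
Conditions: AlMe3, TMSOTf (cat.), CH2Cl2, −78 → −30 °C; aq Rochelle salt
Reagents that add atoms: trimethylaluminium C[Al](C)C
Why: Proposed new method: TMSOTf‑assisted loss of the exocyclic methoxy group from either C6 epimer gives the cyclic peroxycarbenium ion 19, which AlMe3 should methylate along the axial trajectory of the half‑chair that keeps C4–CH3 pseudoequatorial and the C4–O(lactone) bond pseudoaxial, that is, syn to the lactone oxygen and away from a developing 1,3‑diaxial CH3/CH3 clash, so that C6 becomes (S) with axial methyl and equatorial chain; the closest known reaction types are the Lewis‑acid‑mediated substitution of 3‑alkoxy‑1,2‑dioxanes and ‑dioxolanes by allylsilanes, silyl ketene acetals and Et3SiH via peroxycarbenium ions, and the AlMe3 methylation of oxocarbenium ions derived from cyclic ketals, which tolerates an endoperoxide.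

Step 10
Reactants: 20 (12Z)-12,13-didehydroplakortolide L
Product: 21 plakortolide L
Conditions: KO2CN=NCO2K, AcOH, MeOH–CH2Cl2, 0 °C → rt
Reagents that add atoms: none
Why: Diimide generated in situ transfers H2 in a concerted syn fashion to the unhindered 1,2‑disubstituted C12=C13 bond and is known to leave O–O bonds, lactones and arenes intact, so none of the three stereocentres is touched.

## Compound list

1 | cycloheptanone | O=C1CCCCCC1 | starting material
2 | 1-bromocyclohept-1-ene | BrC1=CCCCCC1 | intermediate
3 | (R)-2-methylglycidol = [(2R)-2-methyloxiran-2-yl]methanol | C[C@@]1(CO)CO1 | starting material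
4 | tert-butyl(dimethyl){[(2S)-2-methyloxiran-2-yl]methoxy}silane | C[C@@]1(CO[Si](C)(C)C(C)(C)C)CO1 | intermediate
5 | cyclohept-1-en-1-ylmagnesium bromide (not isolated) | Br[Mg]C1=CCCCCC1 | intermediate
6 | (2S)-1-[(tert-butyldimethylsilyl)oxy]-3-(cyclohept-1-en-1-yl)-2-methylpropan-2-ol | C[C@@](O)(CO[Si](C)(C)C(C)(C)C)CC1=CCCCCC1 | intermediate
7 | (2S)-3-(cyclohept-1-en-1-yl)-2-methylpropane-1,2-diol | C[C@@](O)(CO)CC1=CCCCCC1 | intermediate
8 | (2S)-3-(cyclohept-1-en-1-yl)-2-hydroxy-2-methylpropanal | C[C@@](O)(C=O)CC1=CCCCCC1 | intermediate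
9 | methyl bis(2,2,2-trifluoroethyl)phosphonoacetate | COC(=O)CP(=O)(OCC(F)(F)F)OCC(F)(F)F | starting material
10 | methyl (2Z,4S)-5-(cyclohept-1-en-1-yl)-4-hydroxy-4-methylpent-2-enoate (not isolated) | C[C@@](O)(/C=C\C(=O)OC)CC1=CCCCCC1 | intermediate
11 | (5S)-5-(cyclohept-1-en-1-ylmethyl)-5-methylfuran-2(5H)-one | C[C@]1(CC2=CCCCCC2)C=CC(=O)O1 | intermediate
12 | (6-bromohexyl)benzene | BrCCCCCCc1ccccc1 | starting material
13 | triphenyl(6-phenylhexyl)phosphonium bromide | [Br-].c1ccccc1CCCCCC[P+](c1ccccc1)(c1ccccc1)c1ccccc1 | intermediate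
14 | C6 carbonyl oxide / C12 aldehyde from Criegee cleavage of 11 (not isolated) | C[C@]1(CC(=[O+][O-])CCCCCC=O)C=CC(=O)O1 | intermediate
15 | 7-hydroperoxy-7-methoxy-8-[(2S)-2-methyl-5-oxo-2,5-dihydrofuran-2-yl]octanal (C6 epimers, not isolated) | C[C@]1(CC(OC)(OO)CCCCCC=O)C=CC(=O)O1 | intermediate
16 | 6-[(4aS,7aS)-3-methoxy-4a-methyl-6-oxotetrahydro-3H-furo[3,2-c][1,2]dioxin-3-yl]hexanal (C6 epimers, not isolated) | COC1(CCCCCC=O)C[C@]2(C)OC(=O)C[C@@H]2OO1 | intermediate
17 | triphenyl(6-phenylhexylidene)phosphorane (not isolated) | C(CCCCCc1ccccc1)=P(c1ccccc1)(c1ccccc1)c1ccccc1 | intermediate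
18 | (4aS,7aS)-3-methoxy-4a-methyl-3-[(6Z)-12-phenyldodec-6-en-1-yl]tetrahydro-3H-furo[3,2-c][1,2]dioxin-6(4H)-one (C6 epimers) | COC1(CCCCC/C=C\CCCCCc2ccccc2)C[C@]3(C)OC(=O)C[C@@H]3OO1 | intermediate
19 | cyclic C6 peroxycarbenium ion derived from 18 (not isolated) | [O+]1=C(CCCCC/C=C\CCCCCc2ccccc2)C[C@]3(C)OC(=O)C[C@@H]3O1 | intermediate
20 | (12Z)-12,13-didehydroplakortolide L = (3S,4aS,7aS)-3,4a-dimethyl-3-[(6Z)-12-phenyldodec-6-en-1-yl]tetrahydro-3H-furo[3,2-c][1,2]dioxin-6(4H)-one | C[C@]1(CCCCC/C=C\CCCCCc2ccccc2)C[C@]3(C)OC(=O)C[C@@H]3OO1 | intermediate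
21 | plakortolide L = (3S,4aS,7aS)-3,4a-dimethyl-3-(12-phenyldodecyl)tetrahydro-3H-furo[3,2-c][1,2]dioxin-6(4H)-one; (3S,4S,6S) in plakortolide numbering | C[C@]1(CCCCCCCCCCCCc2ccccc2)C[C@]2(C)OC(=O)C[C@@H]2OO1 | target

## Step count and risks

Total step count: 10.

Longest linear sequence: 8 steps, from 3 through steps 2, 3, 4, 5, 6, 8, 9 and 10.

Steps most likely to fail:

**Step 9 (proposed method).**
- What may go wrong: ionisation of the endocyclic C6–O bond followed by irreversible methylation of the ring‑opened oxocarbenium ion; Lewis‑acid‑induced heterolysis of the O–O bond; proton loss from the cation at C5 or C7; attack of the aluminium reagent on the peroxide.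
- Fallback (known chemistry only): it sets out from 11 and comes back to the route at 20. Reductive ozonolysis of 11 (O3, CH2Cl2, then Me2S) would give the keto aldehyde F1. Aldehyde‑selective Wittig reaction at −78 °C with ylide 17, preformed from 13 and NaHMDS, would give the keto olefin F2. Wittig methylenation of the ketone (Ph3P=CH2) would give the 1,1‑disubstituted olefin F3. Mukaiyama–Isayama peroxysilylation (Co(thd)2, O2, Et3SiH), which favours the 1,1‑disubstituted alkene over the 1,2‑dialkyl olefin and the butenolide, would give the triethylsilyl peroxide F4 as both C6 epimers. Buffered TBAF would release the hydroperoxide F5. Et2NH‑catalysed oxa‑Michael closure would then give 20 together with its C6 epimer F6, to be removed by chromatography.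

**Step 8 (key step).**
- What may go wrong: Criegee fragmentation in the wrong sense (carbonyl oxide on C12); partial attack of ozone on the butenolide; aldol self‑condensation of the aldehyde or base‑induced retro‑Michael decay of the peroxyketal while the ylide is formed slowly by carbonate; oxygen transfer from peroxide to the ylide.
- Fallback: it separates fragment union from peroxide installation and takes the O–O unit from hydrogen peroxide. It sets out from 11 and comes back at 18. Compound 11 is taken by reductive ozonolysis to the keto aldehyde F1 and by low‑temperature Wittig reaction with preformed 17 to the keto olefin F2. Urea–hydrogen peroxide with catalytic Sc(OTf)3 in MeOH would convert the C6 ketone into the methoxy hydroperoxide F7. Catalytic Et2NH in CF3CH2OH would then close the dioxane onto the butenolide to give 18.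

**Step 6.**
- What may go wrong: erosion of Z selectivity at the hindered α‑quaternary aldehyde (the E‑enoate cannot lactonise); α‑ketol rearrangement or self‑condensation of the unprotected hydroxy aldehyde in the basic medium.
- Fallback: it replaces olefination/lactonisation by ring‑closing metathesis. It sets out from 8 and comes back at 11. Wittig methylenation of 8 would give the tertiary allylic alcohol F8. Acylation with acryloyl chloride (iPr2NEt, DMAP) would give the acrylate F9. A second‑generation ruthenium benzylidene metathesis catalyst in refluxing CH2Cl2 would close the butenolide 11, the trisubstituted ring alkene being unreactive.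

## Further compounds

F1 | step 9 | 7-oxo-8-[(2S)-2-methyl-5-oxo-2,5-dihydrofuran-2-yl]octanal | C[C@]1(CC(=O)CCCCCC=O)C=CC(=O)O1
F2 | step 9 | (5S)-5-methyl-5-[(8Z)-2-oxo-14-phenyltetradec-8-en-1-yl]furan-2(5H)-one | C[C@]1(CC(=O)CCCCC/C=C\CCCCCc2ccccc2)C=CC(=O)O1
F3 | step 9 | (5S)-5-methyl-5-[(8Z)-2-methylidene-14-phenyltetradec-8-en-1-yl]furan-2(5H)-one | C[C@]1(CC(=C)CCCCC/C=C\CCCCCc2ccccc2)C=CC(=O)O1
F4 | step 9 | (5S)-5-methyl-5-[(8Z)-2-methyl-14-phenyl-2-(triethylsilylperoxy)tetradec-8-en-1-yl]furan-2(5H)-one (C6 epimers) | C[C@]1(CC(C)(OO[Si](CC)(CC)CC)CCCCC/C=C\CCCCCc2ccccc2)C=CC(=O)O1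
F5 | step 9 | (5S)-5-[(8Z)-2-hydroperoxy-2-methyl-14-phenyltetradec-8-en-1-yl]-5-methylfuran-2(5H)-one (C6 epimers) | C[C@]1(CC(C)(OO)CCCCC/C=C\CCCCCc2ccccc2)C=CC(=O)O1
F6 | step 9 | (6R,12Z)-12,13-didehydro-6-epi-plakortolide L | C[C@@]1(CCCCC/C=C\CCCCCc2ccccc2)C[C@]3(C)OC(=O)C[C@@H]3OO1
F7 | step 8 | (5S)-5-[(8Z)-2-hydroperoxy-2-methoxy-14-phenyltetradec-8-en-1-yl]-5-methylfuran-2(5H)-one (C6 epimers) | C[C@]1(CC(OC)(OO)CCCCC/C=C\CCCCCc2ccccc2)C=CC(=O)O1
F8 | step 6 | (2S)-1-(cyclohept-1-en-1-yl)-2-methylbut-3-en-2-ol | C[C@@](O)(C=C)CC1=CCCCCC1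
F9 | step 6 | (2S)-1-(cyclohept-1-en-1-yl)-2-methylbut-3-en-2-yl prop-2-enoate | C[C@@](OC(=O)C=C)(C=C)CC1=CCCCCC1
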